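- south: substrate 0.12 M; enzyme 0.02 mol%; impurity 15 µM; run made earlier
- flask: substrate 0.12 M; enzyme 0.01 mol%; impurity 15 µM

south run (percent of the substrate charged)

| time / min | product / % |
|---|---|
| 3.00 | 1.1 |
| 10.0 | 2.0 |
| 15.0 | 2.9 |
| 25.0 | 4.0 |
| 40.0 | 6.1 |
| 50.0 | 7.1 |
| 60.0 | 8.1 |

(scatter of a reading: 0.3 percentage points)

1. factor on the rate of making product when 10 % of the substrate are converted if enzyme is charged twice over
2. factor on the rate when 10 % of the substrate are converted if enzyme is charged at 0.05 mol% instead

- what has gone from substrate into another species counts as reacted, even if it can come back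
- no earlier run changes the charge of enzyme; that part of a forecast is a guess

1. In a one-step world the rate follows c_enzyme, which gives a factor 2 for the doubled charge and 5.00 for 0.05 mol%. My decision was whether the flask's 0.01 mol% could stand as the loading.

2. The south run began faster than it went on: I read 1.1 % product at 3.00 min, then a slope of 139 µM min⁻¹ from 15.0 min to 60.0 min. I took this to mean that impurity removes enzyme one for one, which no earlier run tests.

3. In the flask c_enzyme is 12.0 µM and c_impurity is 15 µM, which makes −3.00 µM. That is the enzyme margin, charged c_enzyme minus charged c_impurity: in my reckoning, above zero it is the enzyme standing free after that binding, and below zero it is the impurity left unbound.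

4. The south margin was 9.00 µM, and the doubled charge equals the south charge. At 0.05 mol% the margin is 45.0 µM. In the flask, charged c_enzyme is less than charged c_impurity, so I expected its rate to fade and not to settle at half the south slope. I committed to factors above the one-step pair, with a quotient of 5.00, and I decided to charge above c_impurity in the next run.

5. The forecast gave 3.4 (1.9 to 4) and 4.6 (2.4 to 5.6), a quotient of 1.35, which differs from mine: “I lean towards titration, hedged because this is untested.”

    substrate + enzyme → product + enzyme, rate k1*[substrate]^2.5*[enzyme]/(1 + ([substrate]/Kh1)^2.5) (0.125 M, k = 6520 L²·⁵ mol⁻²·⁵ min⁻¹)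
    enzyme + impurity → spent catalyst (k = 10600 L mol⁻¹ min⁻¹)
    substrate ⇌ dormant form (K = 3.10, k = 0.00106 min⁻¹)

6. The flask gave 47.1 for the doubled charge and 233 for 0.05 mol%. At 5.00 h the flask held 0 % enzyme and 20 % of its impurity charge unbound, and the margin reckons that remainder as 20.0 %. The margins of the two richer charges, 45.0 µM and 9.00 µM, stand in a quotient of 5.00, and the two factors of the flask stand in a quotient of 4.95.

The runs stem from a simulated flask for substances that don't exist; scatter was added.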